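- I ran a stirred vessel of constant volume at constant temperature, with the earlier runs to judge from and winter and dawn to compare.

in all of them: precatalyst 0.5 mol%

| run | substrate | partner | capture agent | free catalyst | remark | time |
|---|---|---|---|---|---|---|
| teal | 13 mM (fed, over 10 min) | 2.5 equiv | 1 mM | 0.5 mol% | run made earlier |  |
| grey | 30 mM (fed, over 10 min) | 2.5 equiv | 1 mM | 0.5 mol% | run made earlier |  |
| ochre | 20 mM (fed, over 10 min) | 2.5 equiv | 1 mM | 0.75 mol% | run made earlier |  |
| winter | 20 mM (fed, over 10 min) | 2.50 equiv | 1.00 mM | 0.5 mol% |  | 20 min |
| dawn | 20 mM | 2.50 equiv | 1.00 mM | 0.5 mol% | everything together at the start | 10 min |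

| run | time / min | target / % | isomer of the product / % | trapped intermediate / % |
|---|---|---|---|---|
| teal | 2.00 | 1.3 | 1.6 | 0 |
| teal | 6.00 | 0 | 0.4 | 0 |
| teal | 12.0 | 5.1 | 1.8 | 0.2 |
| teal | 15.0 | 9.0 | 6.0 | 1.5 |
| teal | 25.0 | 17.4 | 19.0 | 3.1 |
| grey | 2.00 | 0 | 0 | 0.3 |
| grey | 6.00 | 7.5 | 3.7 | 1.8 |
| grey | 12.0 | 27.1 | 27.6 | 0 |
| grey | 15.0 | 30.9 | 41.0 | 1.2 |
| grey | 25.0 | 30.1 | 65.6 | 1.2 |
| ochre | 2.00 | 0.4 | 1.3 | 1.2 |
| ochre | 4.00 | 0 | 0.4 | 0 |
| ochre | 6.00 | 5.2 | 1.1 | 1.3 |
| ochre | 12.0 | 13.0 | 11.4 | 3.0 |
| ochre | 25.0 | 24.5 | 44.6 | 0.8 |

(scatter of a reading: 1 percentage point)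

* the flask that ends with the higher share of target in all that became target or isomer of the product or trapped intermediate, or "neither" when 2 percentage points or less lies between them (winter / dawn / neither)
* share of target in all that became target or isomer of the product or trapped intermediate, winter
* share of target in all that became target or isomer of the product or trapped intermediate, dawn

- what was read earlier has a scatter of 1 percentage point, one standard deviation
- percentages count the whole charge, also what has not yet gone in

- My first estimate was that the share s of target among target, isomer of the product and trapped intermediate simply falls with the clock. The objection came at once: at 12.0 min, teal read 71.8% but grey read 49.5%.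
- Grey and ochre had different charges but the same free catalyst concentration c, 0.150 mM, and at that time ochre read 47.4%, close to grey. So I treated the loss of target as pseudo-first-order, its rate in proportion to c, which I took to stay at its charge.
- For dawn, c times time gave 1.00 mM·min, and this product, free catalyst concentration multiplied by time, is the exposure X that I carried.
- Teal at 15.0 min had X = 0.975 mM·min, close to dawn, and read 54.5%, so that was my figure for dawn.
- Winter had X = 2.00 mM·min, about midway between grey at 12.0 min, which read 49.5%, and grey at 15.0 min, which read 42.3%. That gave me 45.9% for winter.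
- The doubt was that those runs were fed and dawn was not, so dawn's target might be older. But teal's three products summed to 7.10 at 12.0 min and 16.5 at 15.0 min, so more than that first sum arose after the feed had stopped. I kept both figures, which left dawn ahead by 8.6 percentage points, more than the margin.
- The forecast gave dawn as the higher flask, with 43% for winter and 50% for dawn, lower than my dawn figure, on the ground that “exposure time erodes selectivity”.
- Winter ended at 43.5% and dawn at 56.7%, so dawn ended higher.

    substrate + free catalyst → free catalyst + open intermediate (k = 13000 M⁻¹ min⁻¹)
    partner + second catalyst + open intermediate → second catalyst + target (k = 42000 M⁻² min⁻¹)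
    target + free catalyst ⇌ isomer of the product + free catalyst, rate k3*[free catalyst]*[target] forward; the back reaction follows from the equilibrium constant (K = 2.50, k = 2100 M⁻¹ min⁻¹)
    open intermediate + capture agent → trapped intermediate (k = 1.30 M⁻¹ min⁻¹)
    partner + precatalyst → second catalyst + spent reagent (k = 0.670 M⁻¹ min⁻¹)

- A neighbour of dawn was charged with 0.12 mol% of free catalyst, everything else held. Its X was 0.240 mM·min, lower than teal's 0.780 mM·min at 12.0 min, so I reckoned its share above the 71.8% read there. That neighbour gave 83.2%, with 2.98% as isomer of the product and 4.42% of the substrate still unconverted.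

(All runs stem from a simulated flask with constants of no real substance; scatter was added.)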